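The synthesis rests on disconnecting the C4–C4a bond of the 2H-pyran ring, the bond from the vinylic CH to the arene carbon that lies between the oxygen-bearing carbons C5 and C8a. A gold-catalysed 6-endo-dig hydroarylation of an aryl 1,1-dimethylpropargyl ether forms this bond and closes the pyran ring in one operation. The precursor is O-propargylated, mono-MOM-protected methyl orsellinate: its ester blocks the other ortho carbon (future C8), so only C4a can attack the alkyne. The ester then acidifies the adjacent methyl group for lateral lithiation and benzylation (bibenzyl chain at C7) and is finally reduced and extended to the C8 prenyl group before the MOM groups are removed.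

Key step: step 3

Remark on the chemistry: the target has no stereocentre and its only ring alkene (C3=C4) is necessarily cis, so no stereocontrol is required; chromene numbering (O1, C2 … C8a) is used for the bicyclic core.

Step 1
Reactants: 1 methyl 2,4-dihydroxy-6-methylbenzoate (methyl orsellinate)
Product: 2 methyl 2-hydroxy-4-(methoxymethoxy)-6-methylbenzoate
Conditions: MOMCl (1.1 equiv), K2CO3, acetone, 0 °C to rt
Reagents that add atoms: chloromethyl methyl ether (MOMCl), COCCl
Why: Williamson-type O-alkylation that should take place only at the more acidic, unhindered 4-OH, because the 2-OH is held in a hydrogen bond to the ester carbonyl.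

Step 2
Reactants: 2 methyl 2-hydroxy-4-(methoxymethoxy)-6-methylbenzoate
Product: 3 methyl 4-(methoxymethoxy)-6-methyl-2-[(2-methylbut-3-yn-2-yl)oxy]benzoate
Conditions: 3-chloro-3-methylbut-1-yne (1.5 equiv), DBU, CuCl2 (1 mol %), MeCN, 0 °C to rt
Reagents that add atoms: 3-chloro-3-methylbut-1-yne, C#CC(C)(C)Cl
Why: copper-catalysed propargylic etherification, in which the copper acetylide of the chloride ionises to a copper allenylidene that the DBU-generated phenoxide should capture at the tertiary carbon, the amidine base also breaking the hydrogen bond to the ester.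

Step 3
Reactants: 3 methyl 4-(methoxymethoxy)-6-methyl-2-[(2-methylbut-3-yn-2-yl)oxy]benzoate
Product: 4 methyl 5-(methoxymethoxy)-2,2,7-trimethyl-2H-chromene-8-carboxylate
Conditions: Ph3PAuNTf2 (3 mol %), dry CH2Cl2, rt to 40 °C
Reagents that add atoms: none
Why: The cationic monovalent gold complex binds the terminal alkyne of 3 as a π-acid, and the arene carbon ortho to the ether oxygen (C3 of the benzoate, the future C4a) attacks the terminal alkyne carbon (the future C4) in a Friedel–Crafts-type step, so that the new C4–C4a bond is the ring-closing bond; rearomatisation and protodeauration of the vinyl–gold bond at the future C3 then release 4 and the catalyst. The closest known reaction type is the gold- or platinum-catalysed intramolecular hydroarylation of aryl propargyl ethers to 2H-chromenes. The pyran ring closes in the 6-endo-dig mode, favoured over 5-exo-dig closure because the short O–CMe2 tether holds the terminal carbon, not the internal one, over the ortho carbon. No stereocentre is formed. The step needs site selectivity between the two ortho carbons of the ether oxygen, and the substrate secures it because one of them carries the CO2Me group, leaving only the carbon between the two oxygen-bearing carbons, which is also activated by both alkoxy groups and the para methyl group. Chemoselectivity over alkyne hydration should be secured by anhydrous conditions and a non-nucleophilic solvent.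

Step 4
Reactants: 5 4-(hydroxymethyl)phenol (4-hydroxybenzyl alcohol)
Product: 6 [4-(methoxymethoxy)phenyl]methanol
Conditions: MOMCl (1.05 equiv), K2CO3, acetone, 0 °C to rt
Reagents that add atoms: chloromethyl methyl ether (MOMCl), COCCl
Why: chemoselective Williamson etherification, since carbonate deprotonates only the phenol and leaves the benzylic alcohol untouched.

Step 5
Reactants: 6 [4-(methoxymethoxy)phenyl]methanol
Product: 7 1-(bromomethyl)-4-(methoxymethoxy)benzene
Conditions: CBr4, PPh3, CH2Cl2, 0 °C; used at once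
Reagents that add atoms: tetrabromomethane, BrC(Br)(Br)Br
Why: Appel reaction, whose neutral conditions the MOM acetal should tolerate.

Step 6
Reactants: 4 methyl 5-(methoxymethoxy)-2,2,7-trimethyl-2H-chromene-8-carboxylate; 7 1-(bromomethyl)-4-(methoxymethoxy)benzene
Product: 9 methyl 5-(methoxymethoxy)-7-{2-[4-(methoxymethoxy)phenyl]ethyl}-2,2-dimethyl-2H-chromene-8-carboxylate, via benzylic organolithium 8 (not isolated)
Conditions: LiN(i-Pr)2 (1.15 equiv), THF, −78 °C; then 7, −78 to −30 °C
Reagents that add atoms: none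
Why: lateral lithiation of an ortho-toluate, in which the C7 methyl group is acidified by the ortho ester (extended enolate 8) and SN2 alkylation with the benzylic bromide should give the bibenzyl, the doubly ortho-substituted ester resisting self-condensation.

Step 7
Reactants: 9 methyl 5-(methoxymethoxy)-7-{2-[4-(methoxymethoxy)phenyl]ethyl}-2,2-dimethyl-2H-chromene-8-carboxylate
Product: 10 [5-(methoxymethoxy)-7-{2-[4-(methoxymethoxy)phenyl]ethyl}-2,2-dimethyl-2H-chromen-8-yl]methanol
Conditions: LiAlH4, THF, 0 °C to rt; aqueous NaOH work-up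
Reagents that add atoms: none
Why: hydride reduction of the ester to the primary benzylic alcohol, to which the chromene alkene and the MOM acetals are inert.

Step 8
Reactants: 10 [5-(methoxymethoxy)-7-{2-[4-(methoxymethoxy)phenyl]ethyl}-2,2-dimethyl-2H-chromen-8-yl]methanol
Product: 13 5-(methoxymethoxy)-7-{2-[4-(methoxymethoxy)phenyl]ethyl}-2,2-dimethyl-8-(3-methylbut-2-en-1-yl)-2H-chromene, via benzylic mesylate 11 (not isolated), via benzylic chloride 12 (not isolated)
Conditions: MsCl, Et3N, LiCl, THF, −20 to 0 °C; then (CH3)2C=CHMgBr (3 equiv), Li2CuCl4 (5 mol %), −30 to 0 °C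
Reagents that add atoms: (2-methylprop-1-en-1-yl)magnesium bromide, CC(C)=C[Mg]Br; methanesulfonyl chloride, CS(=O)(=O)Cl (in 11 only); lithium chloride, [Li+].[Cl-] (in 12 only)
Why: the electron-rich benzylic mesylate should collapse to the chloride in the flask, and copper-catalysed Grignard cross-coupling at the benzylic carbon with the alkenyl nucleophile installs the isobutenyl unit, completing the prenyl group with its trisubstituted alkene already in place (excess Grignard reagent absorbs the ammonium salt).

Step 9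
Reactants: 13 5-(methoxymethoxy)-7-{2-[4-(methoxymethoxy)phenyl]ethyl}-2,2-dimethyl-8-(3-methylbut-2-en-1-yl)-2H-chromene
Product: 14 7-[2-(4-hydroxyphenyl)ethyl]-2,2-dimethyl-8-(3-methylbut-2-en-1-yl)-2H-chromen-5-ol (target)
Conditions: HCl (3 M aq., cat.), MeOH, rt to 40 °C
Reagents that add atoms: none
Why: acid-catalysed acetal exchange should remove both MOM groups, and the prenyl group cannot cyclise to a chroman because its neighbours are the ring oxygen O1 and the C7 chain, not a free phenol.

Compound list
1 | methyl 2,4-dihydroxy-6-methylbenzoate (methyl orsellinate) | COC(=O)c1c(C)cc(O)cc1O | starting material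
2 | methyl 2-hydroxy-4-(methoxymethoxy)-6-methylbenzoate | COC(=O)c1c(C)cc(OCOC)cc1O | intermediate
3 | methyl 4-(methoxymethoxy)-6-methyl-2-[(2-methylbut-3-yn-2-yl)oxy]benzoate | COC(=O)c1c(C)cc(OCOC)cc1OC(C)(C)C#C | intermediate
4 | methyl 5-(methoxymethoxy)-2,2,7-trimethyl-2H-chromene-8-carboxylate | COC(=O)c1c(C)cc(OCOC)c2C=CC(C)(C)Oc12 | intermediate
5 | 4-(hydroxymethyl)phenol (4-hydroxybenzyl alcohol) | OCc1ccc(O)cc1 | starting material
6 | [4-(methoxymethoxy)phenyl]methanol | COCOc1ccc(CO)cc1 | intermediate
7 | 1-(bromomethyl)-4-(methoxymethoxy)benzene | COCOc1ccc(CBr)cc1 | intermediate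
8 | {[8-(methoxycarbonyl)-5-(methoxymethoxy)-2,2-dimethyl-2H-chromen-7-yl]methyl}lithium | [Li]Cc1cc(OCOC)c2C=CC(C)(C)Oc2c1C(=O)OC | intermediate
9 | methyl 5-(methoxymethoxy)-7-{2-[4-(methoxymethoxy)phenyl]ethyl}-2,2-dimethyl-2H-chromene-8-carboxylate | COCOc1ccc(CCc2cc(OCOC)c3C=CC(C)(C)Oc3c2C(=O)OC)cc1 | intermediate
10 | [5-(methoxymethoxy)-7-{2-[4-(methoxymethoxy)phenyl]ethyl}-2,2-dimethyl-2H-chromen-8-yl]methanol | COCOc1ccc(CCc2cc(OCOC)c3C=CC(C)(C)Oc3c2CO)cc1 | intermediate
11 | [5-(methoxymethoxy)-7-{2-[4-(methoxymethoxy)phenyl]ethyl}-2,2-dimethyl-2H-chromen-8-yl]methyl methanesulfonate | COCOc1ccc(CCc2cc(OCOC)c3C=CC(C)(C)Oc3c2COS(C)(=O)=O)cc1 | intermediate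
12 | 8-(chloromethyl)-5-(methoxymethoxy)-7-{2-[4-(methoxymethoxy)phenyl]ethyl}-2,2-dimethyl-2H-chromene | COCOc1ccc(CCc2cc(OCOC)c3C=CC(C)(C)Oc3c2CCl)cc1 | intermediate
13 | 5-(methoxymethoxy)-7-{2-[4-(methoxymethoxy)phenyl]ethyl}-2,2-dimethyl-8-(3-methylbut-2-en-1-yl)-2H-chromene | COCOc1ccc(CCc2cc(OCOC)c3C=CC(C)(C)Oc3c2CC=C(C)C)cc1 | intermediate
14 | 7-[2-(4-hydroxyphenyl)ethyl]-2,2-dimethyl-8-(3-methylbut-2-en-1-yl)-2H-chromen-5-ol | CC(C)=CCc1c(CCc2ccc(O)cc2)cc(O)c2c1OC(C)(C)C=C2 | target

Total step count: 9. Longest linear sequence: 7 steps (steps 1, 2, 3, 6, 7, 8, 9); steps 4 and 5 form the side branch that joins in step 6.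

Steps most likely to fail

Step 2. The hydrogen-bonded, ester-flanked phenoxide may be too weak a nucleophile to capture the tertiary propargylic copper intermediate, so that the chloride is consumed by elimination and oligomerisation while the phenol remains. The fallback sets out from 2 and comes back to the route at 13; it never alkylates the chelated phenol with a tertiary electrophile and moves the ring closure to the end.
- Compound 2 is O-allylated (allyl bromide, K2CO3, DMF, 60 °C) to methyl 4-(methoxymethoxy)-6-methyl-2-(prop-2-en-1-yloxy)benzoate F1.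
- Lateral lithiation (LiN(i-Pr)2, THF, −78 °C) gives {[2-(methoxycarbonyl)-5-(methoxymethoxy)-3-(prop-2-en-1-yloxy)phenyl]methyl}lithium F2, which is benzylated with 7 to methyl 4-(methoxymethoxy)-6-{2-[4-(methoxymethoxy)phenyl]ethyl}-2-(prop-2-en-1-yloxy)benzoate F3.
- LiAlH4 reduction gives [4-(methoxymethoxy)-2-{2-[4-(methoxymethoxy)phenyl]ethyl}-6-(prop-2-en-1-yloxy)phenyl]methanol F4.
- PPh3 and N-chlorosuccinimide convert it to 2-(chloromethyl)-5-(methoxymethoxy)-1-{2-[4-(methoxymethoxy)phenyl]ethyl}-3-(prop-2-en-1-yloxy)benzene F5, which is coupled with (CH3)2C=CHMgBr and Li2CuCl4 to 5-(methoxymethoxy)-1-{2-[4-(methoxymethoxy)phenyl]ethyl}-2-(3-methylbut-2-en-1-yl)-3-(prop-2-en-1-yloxy)benzene F6.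
- Deallylation with Pd(PPh3)4 (zerovalent palladium) and morpholine frees the no longer chelated phenol 5-(methoxymethoxy)-3-{2-[4-(methoxymethoxy)phenyl]ethyl}-2-(3-methylbut-2-en-1-yl)phenol F7.
- Propargylation under the conditions of step 2 gives 5-(methoxymethoxy)-1-{2-[4-(methoxymethoxy)phenyl]ethyl}-2-(3-methylbut-2-en-1-yl)-3-[(2-methylbut-3-yn-2-yl)oxy]benzene F8.
- Ph3PAuNTf2 then closes the pyran ring at the only free ortho carbon of F8 to give 13.

Step 3. The gold catalyst may be sequestered by the neighbouring ester carbonyl, or it may hydrate the alkyne or ionise the tertiary propargylic C–O bond faster than the deactivated arene attacks. The fallback sets out from 3 and comes back at 4, keeping the same ring-closing bond but using a stoichiometric electrophile.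
- Iodocyclisation (I2, NaHCO3, MeNO2, rt) should give methyl 3-iodo-5-(methoxymethoxy)-2,2,7-trimethyl-2H-chromene-8-carboxylate F9 by 6-endo-dig iodoarylation.
- The vinylic iodide is then removed by palladium-catalysed formate reduction (Pd(OAc)2, PPh3, HCO2H, Et3N, DMF, 60 °C) to give 4.

Step 8. The doubly oxygen-activated benzylic chloride 12 may ionise faster than it couples, leading to Friedel–Crafts self-alkylation or Wurtz-type homocoupling. The fallback sets out from 10 and comes back at 13, replacing the labile chloride and the hard nucleophile by a stable carbonate and a boron reagent.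
- Compound 10 is acylated (ClCO2Me, pyridine, CH2Cl2, 0 °C) to [5-(methoxymethoxy)-7-{2-[4-(methoxymethoxy)phenyl]ethyl}-2,2-dimethyl-2H-chromen-8-yl]methyl methyl carbonate F10.
- Suzuki–Miyaura coupling with 2-methylprop-1-enylboronic acid pinacol ester (Pd(OAc)2, DPEphos, K2CO3, toluene, 80 °C; ionisation by zerovalent palladium to an η3-benzyl complex, then transmetalation and reductive elimination) gives 13.

Further compounds
F1 | step 2 | methyl 4-(methoxymethoxy)-6-methyl-2-(prop-2-en-1-yloxy)benzoate | C=CCOc1cc(OCOC)cc(C)c1C(=O)OC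
F2 | step 2 | {[2-(methoxycarbonyl)-5-(methoxymethoxy)-3-(prop-2-en-1-yloxy)phenyl]methyl}lithium | [Li]Cc1cc(OCOC)cc(OCC=C)c1C(=O)OC
F3 | step 2 | methyl 4-(methoxymethoxy)-6-{2-[4-(methoxymethoxy)phenyl]ethyl}-2-(prop-2-en-1-yloxy)benzoate | C=CCOc1cc(OCOC)cc(CCc2ccc(OCOC)cc2)c1C(=O)OC
F4 | step 2 | [4-(methoxymethoxy)-2-{2-[4-(methoxymethoxy)phenyl]ethyl}-6-(prop-2-en-1-yloxy)phenyl]methanol | C=CCOc1cc(OCOC)cc(CCc2ccc(OCOC)cc2)c1CO
F5 | step 2 | 2-(chloromethyl)-5-(methoxymethoxy)-1-{2-[4-(methoxymethoxy)phenyl]ethyl}-3-(prop-2-en-1-yloxy)benzene | C=CCOc1cc(OCOC)cc(CCc2ccc(OCOC)cc2)c1CCl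
F6 | step 2 | 5-(methoxymethoxy)-1-{2-[4-(methoxymethoxy)phenyl]ethyl}-2-(3-methylbut-2-en-1-yl)-3-(prop-2-en-1-yloxy)benzene | C=CCOc1cc(OCOC)cc(CCc2ccc(OCOC)cc2)c1CC=C(C)C
F7 | step 2 | 5-(methoxymethoxy)-3-{2-[4-(methoxymethoxy)phenyl]ethyl}-2-(3-methylbut-2-en-1-yl)phenol | Oc1cc(OCOC)cc(CCc2ccc(OCOC)cc2)c1CC=C(C)C
F8 | step 2 | 5-(methoxymethoxy)-1-{2-[4-(methoxymethoxy)phenyl]ethyl}-2-(3-methylbut-2-en-1-yl)-3-[(2-methylbut-3-yn-2-yl)oxy]benzene | C#CC(C)(C)Oc1cc(OCOC)cc(CCc2ccc(OCOC)cc2)c1CC=C(C)C
F9 | step 3 | methyl 3-iodo-5-(methoxymethoxy)-2,2,7-trimethyl-2H-chromene-8-carboxylate | COC(=O)c1c(C)cc(OCOC)c2C=C(I)C(C)(C)Oc12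
F10 | step 8 | [5-(methoxymethoxy)-7-{2-[4-(methoxymethoxy)phenyl]ethyl}-2,2-dimethyl-2H-chromen-8-yl]methyl methyl carbonate | COCOc1ccc(CCc2cc(OCOC)c3C=CC(C)(C)Oc3c2COC(=O)OC)cc1
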